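**Retrosynthetic overview**
1. Feature: going round ring B (the central ring), the six carbons carry acyl, OH, CH2–ring A, OH, CH2–ring C, OH. This strict carbon/oxygen alternation is the folded C1–C6 segment of an 8-methyl-3,5,7-trioxodecanoate with arylmethyl branches on C2 and C4; the C7–C10 tail is the (S)-2-methylbutanoyl group.
2. Key disconnection: the ring B bond between the acyl-bearing carbon (chain C6) and the adjacent C–OH carbon (chain C1) is opened to the methyl triketo ester. In the forward sense this is a Mg(OMe)2-templated Claisen folding.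
3. Triketo ester: C6–C7 comes from a diketo ester trianion and the Weinreb amide of (S)-2-methylbutanoic acid (stereocentre bought, brought in last). C4–C5 comes from a β-keto ester dianion and an acetyl donor. C2–C3 comes from Claisen self-condensation of a single arylpropanoate, which is possible because rings A and C are identical.
4. The arylpropanoate is made from 2-methylphloroglucinol by formylation, para-O-methylation, benzylation, olefination and conjugate reduction. After ring closure come debenzylation and twofold butanoylation at the one free CH of rings A and C.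
5. Ring order: rings A and C are present from the start (2-methylphloroglucinol). Ring B is the only ring formed.

Key step: step 10

Remark on the chemistry: the β-keto ester, the diketo ester and the triketo ester are handled as mixtures of keto–enol tautomers and of C2/C4 epimers and are drawn in the keto form. These centres vanish on aromatisation. The decanoate numbering C1–C10 is used for the chain throughout, and Ar = 2,6-bis(benzyloxy)-4-methoxy-3-methylphenyl.

Step 1
Reactants: 1 2-methylphloroglucinol (2-methylbenzene-1,3,5-triol)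
Product: 3 2,4,6-trihydroxy-3-methylbenzaldehyde, via aryl iminium chloride 2 (not isolated)
Conditions: POCl3 (1.1 equiv), DMF, EtOAc, 0 °C → rt; then H2O
Reagents that add atoms: N,N-dimethylformamide CN(C)C=O; water O
Why: Vilsmeier–Haack formylation; the two free ring positions of 1 are equivalent and strongly activated, and the first formyl group deactivates the ring enough for one equivalent of reagent to stop at the monoaldehyde.

Step 2
Reactants: 3 2,4,6-trihydroxy-3-methylbenzaldehyde
Product: 4 2,6-dihydroxy-4-methoxy-3-methylbenzaldehyde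
Conditions: Me2SO4 (1.0 equiv), K2CO3 (1.0 equiv), acetone, rt
Reagents that add atoms: dimethyl sulfate COS(=O)(=O)OC
Why: Chemoselective Williamson-type O-methylation; the 2- and 6-hydroxyls flank the formyl group and are held back by hydrogen bonding to it, so with one equivalent each of base and electrophile the free, acidic 4-OH para to the aldehyde should react first.

Step 3
Reactants: 4 2,6-dihydroxy-4-methoxy-3-methylbenzaldehyde
Product: 5 2,6-bis(benzyloxy)-4-methoxy-3-methylbenzaldehyde
Conditions: BnBr (2.5 equiv), K2CO3 (3 equiv), DMF, 60 °C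
Reagents that add atoms: benzyl bromide BrCc1ccccc1
Why: Williamson ether synthesis in a polar solvent with heat and excess halide alkylates both chelated ortho-hydroxyls, and the aldehyde-deactivated ring resists C-benzylation.

Step 4
Reactants: 5 2,6-bis(benzyloxy)-4-methoxy-3-methylbenzaldehyde; 6 trimethyl phosphonoacetate
Product: 7 methyl (E)-3-[2,6-bis(benzyloxy)-4-methoxy-3-methylphenyl]prop-2-enoate
Conditions: NaH, THF, 0 °C → rt
Reagents that add atoms: none
Why: Horner–Wadsworth–Emmons olefination with a stabilised phosphonate tolerates the two ortho substituents and gives the E-cinnamate, whose geometry is erased in the next step.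

Step 5
Reactants: 7 methyl (E)-3-[2,6-bis(benzyloxy)-4-methoxy-3-methylphenyl]prop-2-enoate
Product: 8 methyl 3-[2,6-bis(benzyloxy)-4-methoxy-3-methylphenyl]propanoate
Conditions: NaBH4 (excess), NiCl2·6H2O (cat.), MeOH–THF, 0 °C
Reagents that add atoms: none
Why: Conjugate reduction with nickel boride made from NiCl2 and NaBH4 saturates the cinnamate C=C bond and leaves the ester and the aryl benzyl ethers alone, whereas hydrogenation over palladium would cleave the benzyl ethers.

Step 6
Reactants: 8 methyl 3-[2,6-bis(benzyloxy)-4-methoxy-3-methylphenyl]propanoate (two equivalents)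
Product: 9 methyl 5-Ar-2-(Ar-methyl)-3-oxopentanoate (racemic, C2 epimerisable)
Conditions: NaH (0.6 equiv per 8), MeOH (cat.), THF, reflux; then AcOH
Reagents that add atoms: none
Why: Claisen self-condensation of an ester with two α-hydrogens, driven by deprotonation of the β-keto ester formed; one operation lays down chain atoms C1–C4 together with both arylmethyl groups.

Step 7
Reactants: 9 methyl 5-Ar-2-(Ar-methyl)-3-oxopentanoate; 10 N-methoxy-N-methylacetamide
Product: 12 methyl 2,4-bis(Ar-methyl)-3,5-dioxohexanoate, via dilithium dienolate 11 (not isolated)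
Conditions: LiN(iPr)2 (2.2 equiv), THF, −78 → 0 °C; 10 (1.2 equiv), −78 → 0 °C; then cold 1 M HCl
Reagents that add atoms: none
Why: γ-Acylation of a β-keto ester dianion (Weinreb ketone synthesis); once C2 is deprotonated C4 is the only enolisable site left, its more basic carbon attacks the amide, and the lithium-chelated adduct lasts until the quench, so neither over-addition nor proton transfer from the product should interfere.

Step 8
Reactants: 13 (S)-2-methylbutanoic acid
Product: 15 (S)-N-methoxy-N,2-dimethylbutanamide, via acyl imidazole 14 (not isolated)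
Conditions: 1,1'-carbonyldiimidazole, CH2Cl2, 0 °C → rt; then MeNH(OMe)·HCl, rt
Reagents that add atoms: N,O-dimethylhydroxylamine hydrochloride CNOC.Cl; 1,1'-carbonyldiimidazole O=C(n1ccnc1)n1ccnc1 (imidazolyl group of 14 only)
Why: Amide formation through the acyl imidazole needs neither strong base nor an acid chloride, so the purchased S stereocentre, which bears only alkyl groups, is carried over unchanged.

Step 9
Reactants: 12 methyl 2,4-bis(Ar-methyl)-3,5-dioxohexanoate; 15 (S)-N-methoxy-N,2-dimethylbutanamide
Product: 17 methyl (8S)-2,4-bis(Ar-methyl)-8-methyl-3,5,7-trioxodecanoate, via trilithium trienolate 16 (not isolated)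
Conditions: LiN(iPr)2 (3.2 equiv), THF, −78 → 0 °C; 15 (1.1 equiv), −78 → −10 °C; then cold 1 M HCl
Reagents that add atoms: none
Why: Terminal acylation of a 3,5-dioxo ester trianion with a Weinreb amide; the C6 methyl is the only site left for the third deprotonation and therefore the most nucleophilic carbon, and because the adduct collapses only on acidic quench, C8 never faces amide base as the α-carbon of a free ketone and keeps its S configuration.

Step 10
Reactants: 17 methyl (8S)-2,4-bis(Ar-methyl)-8-methyl-3,5,7-trioxodecanoate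
Product: 19 (S)-1-[3,5-bis[[2,6-bis(benzyloxy)-4-methoxy-3-methylphenyl]methyl]-2,4,6-trihydroxyphenyl]-2-methylbutan-1-one, via acylcyclohexanetrione 18 (not isolated)
Conditions: Mg(OMe)2 (5 equiv), MeOH–THF (degassed), Ar, rt → 60 °C; then cold 1 M HCl
Reagents that add atoms: none
Why: Mg(OMe)2 turns 17 into a magnesium-bridged polyenolate whose neighbouring oxygens share the metal, which bends the chain so that C6 lies next to C1; the C6 carbanion, flanked by the C5 and C7 carbonyls, adds to the ester carbonyl, methoxide departs, and trione 18 tautomerises to the aromatic phenoxide, which makes the sequence irreversible. The closest known reaction is the intramolecular Claisen (Dieckmann-type) condensation of unbranched 3,5,7-trioxo esters, and of their 4-hydroxy-2-pyranone lactones, to 2-acylphloroglucinols with the same reagent. Ring B closes in a 6-exo-trig mode at the ester C=O, with the C5–C6–C7 enolate able to react through its enolexo form. No stereocentre is created: C2 and C4 become sp2 ring carbons, so their epimer mixture converges, and C8 is retained because C7 is enolised only toward the doubly activated C6 and ends as part of a vinylogous carboxylate in the phenoxide. The step needs Claisen folding to win over aldol folding and lactonisation: a C2-to-C7 aldol would require the fully substituted C2 carbon to attack the sec-butyl-shielded, enolised C7 ketone and would leave C2 quaternary, so no arene can form to pull it forward, and any 2-pyranone from O-acylation should be reopened by methoxide and fed back to 17. The benzyl ethers keep rings A and C from acting as phenoxide leaving groups, so the CH2 branches cannot migrate in the basic medium.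

Step 11
Reactants: 19 (S)-1-[3,5-bis[[2,6-bis(benzyloxy)-4-methoxy-3-methylphenyl]methyl]-2,4,6-trihydroxyphenyl]-2-methylbutan-1-one
Product: 20 (S)-1-[3,5-bis[(2,6-dihydroxy-4-methoxy-3-methylphenyl)methyl]-2,4,6-trihydroxyphenyl]-2-methylbutan-1-one
Conditions: H2 (1 atm), 10% Pd/C, EtOAc–MeOH, rt; product kept under Ar
Reagents that add atoms: none
Why: Catalytic hydrogenolysis of the four aryl benzyl ethers under neutral conditions; the hydrogen-bonded acylphloroglucinol ketone and the diarylmethane bridges are not reduced at 1 atm, and no acid or base is present to disturb C8.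

Step 12
Reactants: 20 (S)-1-[3,5-bis[(2,6-dihydroxy-4-methoxy-3-methylphenyl)methyl]-2,4,6-trihydroxyphenyl]-2-methylbutan-1-one; 21 butanoic acid
Product: 22 agrimol B
Conditions: 21 (6 equiv), BF3·OEt2, Ar, 60 °C; then aq NaOAc
Reagents that add atoms: none
Why: Friedel–Crafts acylation of phloroglucinol monoethers with a carboxylic acid in BF3·OEt2; rings A and C each offer a single C–H flanked by OH and OMe and para to OH while ring B has none, any O-acylation is funnelled to the ortho-hydroxy ketone by Fries rearrangement, and BF3, unlike AlCl3 or BCl3, should not cleave the methyl ether next to the new ketone.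

**Compound list**
1 | 2-methylphloroglucinol | Cc1c(O)cc(O)cc1O | starting material
2 | [(2,4,6-trihydroxy-3-methylphenyl)methylidene]dimethylazanium chloride | C[N+](C)=Cc1c(O)cc(O)c(C)c1O.[Cl-] | intermediate
3 | 2,4,6-trihydroxy-3-methylbenzaldehyde | O=Cc1c(O)cc(O)c(C)c1O | intermediate
4 | 2,6-dihydroxy-4-methoxy-3-methylbenzaldehyde | O=Cc1c(O)cc(OC)c(C)c1O | intermediate
5 | 2,6-bis(benzyloxy)-4-methoxy-3-methylbenzaldehyde | O=Cc1c(OCc2ccccc2)cc(OC)c(C)c1OCc1ccccc1 | intermediate
6 | trimethyl phosphonoacetate | COC(=O)CP(=O)(OC)OC | starting material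
7 | methyl (E)-3-[2,6-bis(benzyloxy)-4-methoxy-3-methylphenyl]prop-2-enoate | COC(=O)/C=C/c1c(OCc2ccccc2)cc(OC)c(C)c1OCc1ccccc1 | intermediate
8 | methyl 3-[2,6-bis(benzyloxy)-4-methoxy-3-methylphenyl]propanoate | COC(=O)CCc1c(OCc2ccccc2)cc(OC)c(C)c1OCc1ccccc1 | intermediate
9 | methyl 5-[2,6-bis(benzyloxy)-4-methoxy-3-methylphenyl]-2-[[2,6-bis(benzyloxy)-4-methoxy-3-methylphenyl]methyl]-3-oxopentanoate (racemic at C2) | COC(=O)C(Cc1c(OCc2ccccc2)cc(OC)c(C)c1OCc1ccccc1)C(=O)CCc1c(OCc2ccccc2)cc(OC)c(C)c1OCc1ccccc1 | intermediate
10 | N-methoxy-N-methylacetamide | CON(C)C(C)=O | starting material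
11 | dilithium dienolate of 9 (deprotonated at C2 and C4) | [Li+].[Li+].COC([O-])=C(Cc1c(OCc2ccccc2)cc(OC)c(C)c1OCc1ccccc1)C([O-])=CCc1c(OCc2ccccc2)cc(OC)c(C)c1OCc1ccccc1 | intermediate
12 | methyl 2,4-bis[[2,6-bis(benzyloxy)-4-methoxy-3-methylphenyl]methyl]-3,5-dioxohexanoate (C2/C4 epimer mixture) | COC(=O)C(Cc1c(OCc2ccccc2)cc(OC)c(C)c1OCc1ccccc1)C(=O)C(Cc1c(OCc2ccccc2)cc(OC)c(C)c1OCc1ccccc1)C(C)=O | intermediate
13 | (S)-2-methylbutanoic acid | CC[C@H](C)C(=O)O | starting material
14 | (S)-1-(imidazol-1-yl)-2-methylbutan-1-one | CC[C@H](C)C(=O)n1ccnc1 | intermediate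
15 | (S)-N-methoxy-N,2-dimethylbutanamide | CC[C@H](C)C(=O)N(C)OC | intermediate
16 | trilithium trienolate of 12 (deprotonated at C2, C4 and C6) | [Li+].[Li+].[Li+].COC([O-])=C(Cc1c(OCc2ccccc2)cc(OC)c(C)c1OCc1ccccc1)C([O-])=C(Cc1c(OCc2ccccc2)cc(OC)c(C)c1OCc1ccccc1)C([O-])=C | intermediate
17 | methyl (8S)-2,4-bis[[2,6-bis(benzyloxy)-4-methoxy-3-methylphenyl]methyl]-8-methyl-3,5,7-trioxodecanoate (C2/C4 epimer mixture) | COC(=O)C(Cc1c(OCc2ccccc2)cc(OC)c(C)c1OCc1ccccc1)C(=O)C(Cc1c(OCc2ccccc2)cc(OC)c(C)c1OCc1ccccc1)C(=O)CC(=O)[C@@H](C)CC | intermediate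
18 | 2,4-bis[[2,6-bis(benzyloxy)-4-methoxy-3-methylphenyl]methyl]-6-[(S)-2-methylbutanoyl]cyclohexane-1,3,5-trione | O=C([C@@H](C)CC)C1C(=O)C(Cc2c(OCc3ccccc3)cc(OC)c(C)c2OCc2ccccc2)C(=O)C(Cc2c(OCc3ccccc3)cc(OC)c(C)c2OCc2ccccc2)C1=O | intermediate
19 | (S)-1-[3,5-bis[[2,6-bis(benzyloxy)-4-methoxy-3-methylphenyl]methyl]-2,4,6-trihydroxyphenyl]-2-methylbutan-1-one | O=C([C@@H](C)CC)c1c(O)c(Cc2c(OCc3ccccc3)cc(OC)c(C)c2OCc2ccccc2)c(O)c(Cc2c(OCc3ccccc3)cc(OC)c(C)c2OCc2ccccc2)c1O | intermediate
20 | (S)-1-[3,5-bis[(2,6-dihydroxy-4-methoxy-3-methylphenyl)methyl]-2,4,6-trihydroxyphenyl]-2-methylbutan-1-one | O=C([C@@H](C)CC)c1c(O)c(Cc2c(O)cc(OC)c(C)c2O)c(O)c(Cc2c(O)cc(OC)c(C)c2O)c1O | intermediate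
21 | butanoic acid | CCCC(=O)O | starting material
22 | agrimol B, (S)-1-[3,5-bis[(3-butanoyl-2,6-dihydroxy-4-methoxy-5-methylphenyl)methyl]-2,4,6-trihydroxyphenyl]-2-methylbutan-1-one | CCCC(=O)c1c(O)c(Cc2c(O)c(Cc3c(O)c(C)c(OC)c(C(=O)CCC)c3O)c(O)c(C(=O)[C@@H](C)CC)c2O)c(O)c(C)c1OC | target

**Step count**
Total: 12 steps. Longest linear sequence: 11 steps (steps 1–7 and 9–12). Step 8 is a one-step side branch.

**Steps most likely to fail**

Step 10. Methoxide may cleave the poorly enolised, C4-branched β-diketone by retro-Claisen fragmentation faster than the crowded C6–C1 bond forms. The material may also rest at the lactone stage, because closure creates a hexasubstituted ring. The fallback takes ring B ready-made instead of folding it; it sets out from 5 and 13 and returns at 19. Aldehyde 5 is reduced with NaBH4 in MeOH–THF to [2,6-bis(benzyloxy)-4-methoxy-3-methylphenyl]methanol F1. Separately, commercial phloroglucinol is C-acylated with acid 13 in BF3·OEt2 to (S)-2-methyl-1-(2,4,6-trihydroxyphenyl)butan-1-one F2. Twofold Friedel–Crafts benzylation of the two free ring carbons of F2 with two equivalents of F1 (Sc(OTf)3 cat., MeCN, 0 °C) then gives 19. F1 is added slowly so that the benzylic cation does not attack its own kind.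

Step 12. In warm BF3·OEt2 the acyl-free, very electron-rich rings A and C may be protonated at the bridge-bearing carbon, so that the CH2 bridges fragment and recombine. The boron-bound ring B ketone may also enolise toward C8, with erosion of configuration. The fallback acylates before deprotection and without a Lewis acid; it sets out from 19 and returns at 22. The three ring B hydroxyls of 19 are esterified with butanoic anhydride, DMAP and pyridine to the ring B tributanoate F3, whose central ring can no longer stabilise a benzylic cation. The free CH of each trialkoxy ring is then acylated with butanoyl trifluoroacetate, made from 21 and (CF3CO)2O in CH2Cl2 at 0 °C → rt, to give the bis(aryl ketone) tributanoate F4. K2CO3 in MeOH removes the three aryl esters to give tetra-O-benzyl agrimol B F5. Hydrogenolysis (H2, 10% Pd/C, EtOAc) delivers 22.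

Step 9. The third deprotonation of the crowded, doubly branched dienolate may stay incomplete. The aggregated trianion may also add so slowly to the α-branched amide that proton transfer and base-induced breakdown of the N-methoxy group take over. The fallback replaces acylation by aldol addition and oxidation; it sets out from 12 and 15 and returns at 17. Amide 15 is reduced with iBu2AlH in CH2Cl2 at −78 °C to (S)-2-methylbutanal F6, which is used at once without chromatography to protect its configuration. This far more electrophilic partner intercepts trianion 16 at −78 °C to give the 7-hydroxy-3,5-dioxo ester F7 (C7 epimers). Dess–Martin periodinane in CH2Cl2 oxidises the carbinol to 17.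

**Further compounds**
F1 | step 10 | [2,6-bis(benzyloxy)-4-methoxy-3-methylphenyl]methanol | OCc1c(OCc2ccccc2)cc(OC)c(C)c1OCc1ccccc1
F2 | step 10 | (S)-2-methyl-1-(2,4,6-trihydroxyphenyl)butan-1-one | CC[C@H](C)C(=O)c1c(O)cc(O)cc1O
F3 | step 12 | 2,4-bis[[2,6-bis(benzyloxy)-4-methoxy-3-methylphenyl]methyl]-6-[(S)-2-methylbutanoyl]benzene-1,3,5-triyl tributanoate | O=C([C@@H](C)CC)c1c(OC(=O)CCC)c(Cc2c(OCc3ccccc3)cc(OC)c(C)c2OCc2ccccc2)c(OC(=O)CCC)c(Cc2c(OCc3ccccc3)cc(OC)c(C)c2OCc2ccccc2)c1OC(=O)CCC
F4 | step 12 | 2,4-bis[[2,6-bis(benzyloxy)-3-butanoyl-4-methoxy-5-methylphenyl]methyl]-6-[(S)-2-methylbutanoyl]benzene-1,3,5-triyl tributanoate | O=C([C@@H](C)CC)c1c(OC(=O)CCC)c(Cc2c(OCc3ccccc3)c(C(=O)CCC)c(OC)c(C)c2OCc2ccccc2)c(OC(=O)CCC)c(Cc2c(OCc3ccccc3)c(C(=O)CCC)c(OC)c(C)c2OCc2ccccc2)c1OC(=O)CCC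
F5 | step 12 | tetra-O-benzyl agrimol B, (S)-1-[3,5-bis[[2,6-bis(benzyloxy)-3-butanoyl-4-methoxy-5-methylphenyl]methyl]-2,4,6-trihydroxyphenyl]-2-methylbutan-1-one | O=C([C@@H](C)CC)c1c(O)c(Cc2c(OCc3ccccc3)c(C(=O)CCC)c(OC)c(C)c2OCc2ccccc2)c(O)c(Cc2c(OCc3ccccc3)c(C(=O)CCC)c(OC)c(C)c2OCc2ccccc2)c1O
F6 | step 9 | (S)-2-methylbutanal | CC[C@H](C)C=O
F7 | step 9 | methyl (8S)-2,4-bis[[2,6-bis(benzyloxy)-4-methoxy-3-methylphenyl]methyl]-7-hydroxy-8-methyl-3,5-dioxodecanoate (C2, C4 and C7 epimer mixture) | COC(=O)C(Cc1c(OCc2ccccc2)cc(OC)c(C)c1OCc1ccccc1)C(=O)C(Cc1c(OCc2ccccc2)cc(OC)c(C)c1OCc1ccccc1)C(=O)CC(O)[C@@H](C)CC
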